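The dihydropyran ring fused to ring B is cut at O1–C2 and C3–C4. Its aryl oxygen and benzylic C4 are ortho neighbours on ring B, a latent ortho-quinone methide; C2 with its two methyl groups and C3 are isobutene. In the key step the twofold-symmetric 5-(benzyloxy)-2-(hydroxymethyl)resorcinol loses water to this quinone methide, which takes up isobutene in an inverse-demand hetero-Diels–Alder reaction and so closes the ring with both bonds at once. The resulting chromanol has one free ortho position; formylation there, O-methylation, chalcone formation, oxidative 1,2-aryl shift to the isoflavone and hydrogenolysis finish the synthesis.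

Key step: step 3

Remark: the target has no stereocentre, so no stereocontrol is needed; the one stereocentre that appears on the way (acetal 11) is racemic and is destroyed in the same step. Isobutene 4 and ketone 9 are taken as commercial.

Step 1
Reactants: 1 2,4,6-trihydroxybenzaldehyde
Product: 2 4-(benzyloxy)-2,6-dihydroxybenzaldehyde
Conditions: BnBr (1.0 equiv), NaHCO3, DMF, rt
Reagents that add atoms: benzyl bromide, BrCc1ccccc1
Why: Williamson etherification; the 4-OH is para to the formyl group and is the only hydroxyl not held in a hydrogen bond to the carbonyl, so it is the most acidic and should be benzylated first by one equivalent of halide with a weak base.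

Step 2
Reactants: 2 4-(benzyloxy)-2,6-dihydroxybenzaldehyde
Product: 3 5-(benzyloxy)-2-(hydroxymethyl)benzene-1,3-diol
Conditions: NaBH4, THF/EtOH, −10 to 0 °C; cold pH 7 buffer; crude product used at once
Reagents that add atoms: none
Why: Hydride reduction of the aldehyde with NaBH4; low temperature and a buffered work-up should keep the electron-rich hydroxybenzyl alcohol from ionising before the alkene is present.

Step 3
Reactants: 3 5-(benzyloxy)-2-(hydroxymethyl)benzene-1,3-diol; 4 2-methylpropene (isobutene)
Product: 6 7-(benzyloxy)-2,2-dimethyl-3,4-dihydro-2H-chromen-5-ol, via ortho-quinone methide 5 (not isolated)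
Conditions: isobutene (condensed, ca. 40 equiv), toluene (0.02 M in 3), steel autoclave, 110 °C
Reagents that add atoms: none
Why: Heating the 2-hydroxybenzyl alcohol unit of 3 should cause 1,4-loss of water to ortho-quinone methide 5; because 3 is twofold-symmetric both flanking hydroxyls give the same species, and the benzyl ether keeps the para oxygen from forming a para-quinone methide. 5 is an electron-poor 1-oxadiene and should add isobutene in an inverse-electron-demand hetero-Diels–Alder reaction, the closest known reaction type being the [4+2] cycloaddition of ortho-quinone methides with unactivated 1,1-disubstituted alkenes to 2,2-disubstituted chromans. The dihydropyran ring closes in this intermolecular [4+2] event itself, through an asynchronous transition state in which the bond from the methide carbon to the alkene CH2 runs ahead of the O–C bond, and the regained aromaticity of ring B drives the reaction. No stereocentre is formed, since C2 carries two methyl groups. The selectivity needed is regiochemical (oxygen to the tertiary carbon) and is secured by the polarisation of both partners: the methide carbon is the electrophilic end, the unsubstituted alkene carbon the nucleophilic end, and the developing positive charge sits on the tertiary carbon that the oxygen then binds. Chemoselectivity against self-condensation of 5 and alkylation of the resorcinol rings is sought by the large excess of alkene, high dilution of 3 and neutral conditions.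

Step 4
Reactants: 6 7-(benzyloxy)-2,2-dimethyl-3,4-dihydro-2H-chromen-5-ol
Product: 7 7-(benzyloxy)-5-hydroxy-2,2-dimethyl-3,4-dihydro-2H-chromene-6-carbaldehyde
Conditions: MgCl2, Et3N, (CH2O)n, MeCN, reflux
Reagents that add atoms: paraformaldehyde (as formaldehyde), C=O
Why: Casnati–Skattebøl ortho-formylation; the magnesium phenoxide delivers formaldehyde only to an ortho carbon, and C6 is the single free ortho position of the 5-OH (C4a is substituted, C8 is para), so the formyl group can only enter between the hydroxyl and the benzyloxy group.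

Step 5
Reactants: 7 7-(benzyloxy)-5-hydroxy-2,2-dimethyl-3,4-dihydro-2H-chromene-6-carbaldehyde
Product: 8 7-(benzyloxy)-5-methoxy-2,2-dimethyl-3,4-dihydro-2H-chromene-6-carbaldehyde
Conditions: MeI, K2CO3, DMF, 40 °C
Reagents that add atoms: iodomethane, CI
Why: Williamson O-methylation of the only free phenol, whose hydrogen bond to the aldehyde is broken by carbonate in DMF; this fixes the methoxy group between the two carbon substituents of ring B.

Step 6
Reactants: 8 7-(benzyloxy)-5-methoxy-2,2-dimethyl-3,4-dihydro-2H-chromene-6-carbaldehyde; 9 1-[4-(benzyloxy)-2-hydroxyphenyl]ethan-1-one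
Product: 10 (2E)-1-[4-(benzyloxy)-2-hydroxyphenyl]-3-[7-(benzyloxy)-5-methoxy-2,2-dimethyl-3,4-dihydro-2H-chromen-6-yl]prop-2-en-1-one
Conditions: KOH (50% aq.), EtOH, rt to 40 °C; then dilute HCl
Reagents that add atoms: none
Why: Claisen–Schmidt condensation; the enolate of 9 adds to the non-enolisable aldehyde 8 and the aldol dehydrates to the conjugated enone in its thermodynamically favoured E geometry.

Step 7
Reactants: 10 (2E)-1-[4-(benzyloxy)-2-hydroxyphenyl]-3-[7-(benzyloxy)-5-methoxy-2,2-dimethyl-3,4-dihydro-2H-chromen-6-yl]prop-2-en-1-one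
Product: 12 7-(benzyloxy)-3-[7-(benzyloxy)-5-methoxy-2,2-dimethyl-3,4-dihydro-2H-chromen-6-yl]-4H-chromen-4-one, via dimethyl acetal 11 (not isolated)
Conditions: Tl(NO3)3·3H2O (1.1 equiv), MeOH/HC(OMe)3, rt; then 10% aq. HCl, 50 °C
Reagents that add atoms: none
Why: Oxidative 1,2-aryl migration of a 2'-hydroxychalcone by trivalent thallium, in which the very electron-rich ring B aryl group shifts from the β- to the α-carbon and the β-carbon is caught by the solvent as dimethyl acetal 11 (racemic stereocentre, lost again), followed by acid-catalysed attack of the phenol on the acetal carbon and loss of both methanol molecules to close the 4-pyranone ring.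

Step 8
Reactants: 12 7-(benzyloxy)-3-[7-(benzyloxy)-5-methoxy-2,2-dimethyl-3,4-dihydro-2H-chromen-6-yl]-4H-chromen-4-one
Product: 13 glycyrrhizaisoflavone C
Conditions: H2 (1 atm), 10% Pd/C, EtOAc/MeOH, rt, followed closely
Reagents that add atoms: none
Why: Hydrogenolysis of the two benzyl aryl ethers over Pd/C at 1 atm, conditions under which the chromone double bond, the methyl ether and the dihydropyran ring should stay intact.

Compound list
1 | 2,4,6-trihydroxybenzaldehyde | O=Cc1c(O)cc(O)cc1O | starting material
2 | 4-(benzyloxy)-2,6-dihydroxybenzaldehyde | O=Cc1c(O)cc(OCc2ccccc2)cc1O | intermediate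
3 | 5-(benzyloxy)-2-(hydroxymethyl)benzene-1,3-diol | OCc1c(O)cc(OCc2ccccc2)cc1O | intermediate
4 | 2-methylpropene (isobutene) | C=C(C)C | starting material
5 | 3-(benzyloxy)-5-hydroxy-6-methylidenecyclohexa-2,4-dien-1-one (ortho-quinone methide; formed in the flask) | C=C1C(=O)C=C(OCc2ccccc2)C=C1O | intermediate
6 | 7-(benzyloxy)-2,2-dimethyl-3,4-dihydro-2H-chromen-5-ol | CC1(C)CCc2c(O)cc(OCc3ccccc3)cc2O1 | intermediate
7 | 7-(benzyloxy)-5-hydroxy-2,2-dimethyl-3,4-dihydro-2H-chromene-6-carbaldehyde | CC1(C)CCc2c(O)c(C=O)c(OCc3ccccc3)cc2O1 | intermediate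
8 | 7-(benzyloxy)-5-methoxy-2,2-dimethyl-3,4-dihydro-2H-chromene-6-carbaldehyde | CC1(C)CCc2c(OC)c(C=O)c(OCc3ccccc3)cc2O1 | intermediate
9 | 1-[4-(benzyloxy)-2-hydroxyphenyl]ethan-1-one | CC(=O)c1ccc(OCc2ccccc2)cc1O | starting material
10 | (2E)-1-[4-(benzyloxy)-2-hydroxyphenyl]-3-[7-(benzyloxy)-5-methoxy-2,2-dimethyl-3,4-dihydro-2H-chromen-6-yl]prop-2-en-1-one | O=C(/C=C/c1c(OC)c2CCC(C)(C)Oc2cc1OCc1ccccc1)c1ccc(OCc2ccccc2)cc1O | intermediate
11 | 1-[4-(benzyloxy)-2-hydroxyphenyl]-2-[7-(benzyloxy)-5-methoxy-2,2-dimethyl-3,4-dihydro-2H-chromen-6-yl]-3,3-dimethoxypropan-1-one (racemic; formed in the flask) | COC(OC)C(c1c(OC)c2CCC(C)(C)Oc2cc1OCc1ccccc1)C(=O)c1ccc(OCc2ccccc2)cc1O | intermediate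
12 | 7-(benzyloxy)-3-[7-(benzyloxy)-5-methoxy-2,2-dimethyl-3,4-dihydro-2H-chromen-6-yl]-4H-chromen-4-one | COc1c2CCC(C)(C)Oc2cc(OCc2ccccc2)c1-c1coc2cc(OCc3ccccc3)ccc2c1=O | intermediate
13 | glycyrrhizaisoflavone C, 7-hydroxy-3-(7-hydroxy-5-methoxy-2,2-dimethyl-3,4-dihydro-2H-chromen-6-yl)-4H-chromen-4-one | COc1c2c(cc(O)c1-c1coc3cc(O)ccc3c1=O)OC(C)(C)CC2 | target

Total step count: 8. Longest linear sequence: 8 steps (1 → 2 → 3 → 6 → 7 → 8 → 10 → 12 → 13).

Steps most likely to fail

Step 3. The quinone methide may be consumed by self-condensation and by Friedel–Crafts alkylation of the electron-rich resorcinol rings faster than the weakly nucleophilic alkene can trap it. The fallback builds the ring without a quinone methide and sets out from aldehyde 2. Wittig olefination with ethyl (triphenylphosphoranylidene)acetate in N,N-diethylaniline at reflux, with lactonisation in the same pot, would give 7-(benzyloxy)-5-hydroxy-2H-chromen-2-one F1. Excess MeMgBr in THF, then catalytic TsOH, would convert the lactone by double addition and cyclodehydration of the allylic tertiary alcohol into 7-(benzyloxy)-2,2-dimethyl-2H-chromen-5-ol F2. Hydrogenation of the C3–C4 double bond with H2 over RhCl(PPh3)3, which leaves the benzyl ether alone, comes back to the route at 6.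

Step 2. The hydroxybenzyl alcohol may ionise during reduction or work-up, so that the quinone methide captures hydride (over-reduction to the methyl arene) or oligomerises before it can be used. The fallback sets out from aldehyde 2 and stores the benzylic carbon as an amine. Reductive amination with morpholine and NaBH(OAc)3 in 1,2-dichloroethane would give the Mannich base 5-(benzyloxy)-2-(morpholin-4-ylmethyl)benzene-1,3-diol F3, which can be purified and kept. Heating F3 with isobutene 4 in toluene at 140 °C would expel morpholine, generate 5 and come back to the route at 6, so that 3 is not needed.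

Step 7. The thallium salt may oxidise the free phenol or the electron-rich ring B (oxidative cyclisation to an aurone, ring oxidation) instead of inducing the aryl shift. The fallback sets out from chalcone 10 and reaches the same skeleton by a 1,2-acyl shift. Protection with NaH and MOMCl in THF would give the 2'-O-methoxymethyl chalcone F4. Weitz–Scheffer epoxidation with H2O2 and NaOH in MeOH/THF would give the racemic trans-epoxide F5. BF3·OEt2 in CH2Cl2 at 0 °C would open the epoxide at the benzylic carbon and shift the aroyl group to give the α-formyl deoxybenzoin F6. HCl in MeOH would then remove the methoxymethyl group and cyclodehydrate, coming back to the route at 12.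

Further compounds
F1 | step 3 | 7-(benzyloxy)-5-hydroxy-2H-chromen-2-one | O=c1ccc2c(O)cc(OCc3ccccc3)cc2o1
F2 | step 3 | 7-(benzyloxy)-2,2-dimethyl-2H-chromen-5-ol | CC1(C)C=Cc2c(O)cc(OCc3ccccc3)cc2O1
F3 | step 2 | 5-(benzyloxy)-2-(morpholin-4-ylmethyl)benzene-1,3-diol | Oc1cc(OCc2ccccc2)cc(O)c1CN1CCOCC1
F4 | step 7 | (2E)-1-[4-(benzyloxy)-2-(methoxymethoxy)phenyl]-3-[7-(benzyloxy)-5-methoxy-2,2-dimethyl-3,4-dihydro-2H-chromen-6-yl]prop-2-en-1-one | COCOc1cc(OCc2ccccc2)ccc1C(=O)/C=C/c1c(OC)c2CCC(C)(C)Oc2cc1OCc1ccccc1
F5 | step 7 | [4-(benzyloxy)-2-(methoxymethoxy)phenyl]{trans-3-[7-(benzyloxy)-5-methoxy-2,2-dimethyl-3,4-dihydro-2H-chromen-6-yl]oxiran-2-yl}methanone (racemic, one enantiomer drawn) | COCOc1cc(OCc2ccccc2)ccc1C(=O)[C@@H]1O[C@H]1c1c(OC)c2CCC(C)(C)Oc2cc1OCc1ccccc1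
F6 | step 7 | 3-[4-(benzyloxy)-2-(methoxymethoxy)phenyl]-2-[7-(benzyloxy)-5-methoxy-2,2-dimethyl-3,4-dihydro-2H-chromen-6-yl]-3-oxopropanal (racemic) | COCOc1cc(OCc2ccccc2)ccc1C(=O)C(C=O)c1c(OC)c2CCC(C)(C)Oc2cc1OCc1ccccc1
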